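**Retrosynthetic overview**

1. Target: methyl (2R)-2-(3-bromo-5-hydroxy-4-methoxyphenyl)-3-(2,3-dibromo-4,5-dihydroxyphenyl)propanoate. Ring A is the dibromocatechol ring, ring B the bromo-hydroxy-methoxyphenyl ring. No ring is built, so there is no order of ring formation; both arenes are bought and only decorated.
2. Last step: fluoride removal of three aryl silyl ethers.
3. Key disconnection: the C2–C3 bond. An electrophilic rhodium carbenoid (the ester α-carbon of a ring B aryldiazoacetate, an enolonium equivalent) inserts into the benzylic C–H bond of a ring A toluene under a chiral dirhodium catalyst. This one step makes the C–C bond and sets the only stereocentre.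
4. Ring B diazo ester: one-carbon homologation of 5-bromoisovanillin to the methyl arylacetate, then silylation and diazo transfer.
5. Ring A toluene: creosol by dibromination, O-demethylation and bis-silylation.

Assumption: 3-bromo-5-hydroxy-4-methoxybenzaldehyde 1 and methyl (methylsulfinyl)methyl sulfide 2 are bought as catalogue compounds.

**Route**

Step 1
Reactants: 1 3-bromo-5-hydroxy-4-methoxybenzaldehyde; 2 methyl (methylsulfinyl)methyl sulfide (FAMSO)
Product: 3 3-bromo-2-methoxy-5-[2-(methylsulfanyl)-2-(methylsulfinyl)ethenyl]phenol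
Conditions: benzyltrimethylammonium hydroxide (Triton B, 40% in MeOH, 1.5 equiv), THF, reflux; aq. HCl work-up
Reagents that add atoms: none
Why: Knoevenagel-type condensation (first stage of the Ogura–Tsuchihashi arylacetic ester synthesis) of the non-enolisable aldehyde with the sulfur-stabilised carbanion of 2, followed by dehydration; the extra base covers the phenol, whose meta-phenoxide is not conjugated to the formyl group and so leaves it electrophilic.

Step 2
Reactants: 3 3-bromo-2-methoxy-5-[2-(methylsulfanyl)-2-(methylsulfinyl)ethenyl]phenol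
Product: 4 methyl 2-(3-bromo-5-hydroxy-4-methoxyphenyl)acetate
Conditions: HCl (ca. 3 M) in MeOH, 0 °C → rt, 16 h
Reagents that add atoms: methanol, CO
Why: Acid-promoted Pummerer-type methanolysis of the ketene dithioacetal S-oxide (second stage of the Ogura–Tsuchihashi synthesis): protonation at the benzylic carbon, capture by methanol and loss of both sulfur groups give the methyl arylacetate directly, leaving the aryl bromide, phenol and aryl methyl ether untouched.

Step 3
Reactants: 4 methyl 2-(3-bromo-5-hydroxy-4-methoxyphenyl)acetate
Product: 6 methyl 2-[3-bromo-5-(tert-butyldimethylsilyloxy)-4-methoxyphenyl]-2-diazoacetate, via silyl ether 5 (not isolated)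
Conditions: TBSCl (1.1 equiv), DBU (1.2 equiv), MeCN, 0 °C → rt, 1 h; then p-ABSA (1.3 equiv), DBU (1.5 equiv), 0 °C → rt, 12 h
Reagents that add atoms: tert-butyldimethylsilyl chloride, CC(C)(C)[Si](C)(C)Cl; 4-acetamidobenzenesulfonyl azide (p-ABSA), CC(=O)Nc1ccc(cc1)S(=O)(=O)N=[N+]=[N-]
Why: Phenol silylation with DBU as base, followed in the same flask by Regitz diazo transfer to the arylacetate enolate, gives the donor/acceptor diazo ester; the silyl ether masks the only O–H that would otherwise capture the rhodium carbenoid in step 7.

Step 4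
Reactants: 7 2-methoxy-4-methylphenol (creosol)
Product: 8 2,3-dibromo-6-methoxy-4-methylphenol
Conditions: Br2 (2.05 equiv), AcOH, 15 °C → rt
Reagents that add atoms: bromine, BrBr
Why: Electrophilic aromatic bromination in which the phenol directs one bromine ortho to OH and the methoxy group directs the other para to itself (the pattern of vanillin → 5,6-dibromovanillin); the order does not matter, and the remaining site between OMe and CH3 is the least reactive.

Step 5
Reactants: 8 2,3-dibromo-6-methoxy-4-methylphenol
Product: 9 3,4-dibromo-5-methylbenzene-1,2-diol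
Conditions: BBr3 (2.5 equiv), CH2Cl2, −78 °C → rt; then H2O, 0 °C
Reagents that add atoms: none
Why: Lewis-acid cleavage of the aryl methyl ether (BBr3 O-demethylation) frees the catechol; the aryl bromides and the methyl group are inert.

Step 6
Reactants: 9 3,4-dibromo-5-methylbenzene-1,2-diol
Product: 10 2,3-dibromo-4,5-bis(tert-butyldimethylsilyloxy)toluene
Conditions: TBSCl (2.6 equiv), imidazole (5 equiv), DMF, rt → 40 °C
Reagents that add atoms: tert-butyldimethylsilyl chloride, CC(C)(C)[Si](C)(C)Cl
Why: Imidazole-mediated silylation of both phenols gives ethers that have no activated C–H bonds, tolerate the carbenoid and still release electron density to the ring.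

Step 7
Reactants: 6 methyl 2-[3-bromo-5-(tert-butyldimethylsilyloxy)-4-methoxyphenyl]-2-diazoacetate; 10 2,3-dibromo-4,5-bis(tert-butyldimethylsilyloxy)toluene
Product: 11 methyl (2R)-2-[3-bromo-5-(tert-butyldimethylsilyloxy)-4-methoxyphenyl]-3-[2,3-dibromo-4,5-bis(tert-butyldimethylsilyloxy)phenyl]propanoate
Conditions: Rh2(S-DOSP)4 (dirhodium tetrakis[(S)-N-(4-dodecylphenylsulfonyl)prolinate], divalent rhodium, 1 mol %), 10 (3 equiv, excess recovered), 2,2-dimethylbutane/PhCF3, 50 °C, 6 added over 3 h by syringe pump
Reagents that add atoms: none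
Why: Davies-type catalytic asymmetric intermolecular C–H insertion, in which the rhodium carbenoid from 6 (an electrophilic ester α-carbon) inserts into the primary benzylic C–H bond of 10 through a hydride-transfer-like three-centre transition state, ring cyclopropanation being blocked by the fully substituted arene; the chiral prolinate pocket fixes the reacting face of the carbenoid and so the new stereocentre, and the S catalyst is chosen because, to my recollection, it gives the R series in such benzylic insertions of methyl aryldiazoacetates (to be checked on the first run against the rotation of the natural product; the antipodal catalyst is equally available).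

Step 8
Reactants: 11 methyl (2R)-2-[3-bromo-5-(tert-butyldimethylsilyloxy)-4-methoxyphenyl]-3-[2,3-dibromo-4,5-bis(tert-butyldimethylsilyloxy)phenyl]propanoate
Product: 12 methyl (2R)-2-(3-bromo-5-hydroxy-4-methoxyphenyl)-3-(2,3-dibromo-4,5-dihydroxyphenyl)propanoate
Conditions: HF·pyridine, pyridine, THF, 0 °C → rt, under argon
Reagents that add atoms: none
Why: Fluoride cleavage of the three aryl silyl ethers (driven by Si–F bond formation) under buffered, non-basic conditions, so the base-sensitive α-aryl ester stereocentre is not epimerised and the methyl ester and aryl methyl ether survive.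

**Compound list**

1 | 3-bromo-5-hydroxy-4-methoxybenzaldehyde (5-bromoisovanillin) | COc1c(O)cc(C=O)cc1Br | starting material
2 | methyl (methylsulfinyl)methyl sulfide (FAMSO) | CSCS(C)=O | starting material
3 | 3-bromo-2-methoxy-5-[2-(methylsulfanyl)-2-(methylsulfinyl)ethenyl]phenol (alkene geometry and sulfur configuration undefined, both lost in step 2) | COc1c(O)cc(C=C(SC)S(C)=O)cc1Br | intermediate
4 | methyl 2-(3-bromo-5-hydroxy-4-methoxyphenyl)acetate | COC(=O)Cc1cc(O)c(OC)c(Br)c1 | intermediate
5 | methyl 2-[3-bromo-5-(tert-butyldimethylsilyloxy)-4-methoxyphenyl]acetate | COC(=O)Cc1cc(O[Si](C)(C)C(C)(C)C)c(OC)c(Br)c1 | intermediate (not isolated)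
6 | methyl 2-[3-bromo-5-(tert-butyldimethylsilyloxy)-4-methoxyphenyl]-2-diazoacetate | COC(=O)C(=[N+]=[N-])c1cc(O[Si](C)(C)C(C)(C)C)c(OC)c(Br)c1 | intermediate
7 | 2-methoxy-4-methylphenol (creosol) | COc1cc(C)ccc1O | starting material
8 | 2,3-dibromo-6-methoxy-4-methylphenol | COc1cc(C)c(Br)c(Br)c1O | intermediate
9 | 3,4-dibromo-5-methylbenzene-1,2-diol | Cc1cc(O)c(O)c(Br)c1Br | intermediate
10 | 2,3-dibromo-4,5-bis(tert-butyldimethylsilyloxy)toluene | Cc1cc(O[Si](C)(C)C(C)(C)C)c(O[Si](C)(C)C(C)(C)C)c(Br)c1Br | intermediate
11 | methyl (2R)-2-[3-bromo-5-(tert-butyldimethylsilyloxy)-4-methoxyphenyl]-3-[2,3-dibromo-4,5-bis(tert-butyldimethylsilyloxy)phenyl]propanoate | COC(=O)[C@H](Cc1cc(O[Si](C)(C)C(C)(C)C)c(O[Si](C)(C)C(C)(C)C)c(Br)c1Br)c1cc(O[Si](C)(C)C(C)(C)C)c(OC)c(Br)c1 | intermediate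
12 | methyl (2R)-2-(3-bromo-5-hydroxy-4-methoxyphenyl)-3-(2,3-dibromo-4,5-dihydroxyphenyl)propanoate | COC(=O)[C@H](Cc1cc(O)c(O)c(Br)c1Br)c1cc(O)c(OC)c(Br)c1 | target

**Step count**

Total: 8 steps. Longest linear sequence: 5 steps (1 → 3 → 4 → 6 → 11 → 12, or 7 → 8 → 9 → 10 → 11 → 12).

**Three steps most likely to fail, with fallbacks**

Step 7 is the main risk. The precedent for primary benzylic insertion is on electron-rich, unhindered 3,4-dioxygenated toluenes. Toluene 10 carries an ortho and a meta bromine, so insertion may lose to carbene dimerisation, and the ee of primary benzylic insertions with methyl esters is typically moderate to good, not excellent. A moderate yield is expected, and 12 may need enrichment by crystallisation. The fallback sets out from 10 and 6 and comes back at 11. Wohl–Ziegler bromination of 10 (NBS, AIBN, PhCF3, 80 °C) gives 2,3-dibromo-4,5-bis(tert-butyldimethylsilyloxy)benzyl bromide F1. Carbene cross-coupling of F1 with 6 under Pd(PPh3)4 (zerovalent palladium, 5 mol %), iPr2NH, MeCN, 60 °C proceeds by benzylic oxidative addition, carbene migratory insertion and β-hydride elimination; the benzylic bromide should add much faster than the hindered aryl bromides. It gives methyl (E)-2-[3-bromo-5-(tert-butyldimethylsilyloxy)-4-methoxyphenyl]-3-[2,3-dibromo-4,5-bis(tert-butyldimethylsilyloxy)phenyl]prop-2-enoate F2. The C–C bond is still made at the electrophilic carbene carbon. Asymmetric hydrogenation of F2 with an [Ir(cod)(PHOX)]BArF-type catalyst (H2, 50 bar, CH2Cl2; ligand enantiomer chosen by screening to give R) then sets the stereocentre and gives 11.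

Step 1 is the second risk. The free phenol consumes base, and the condensation may stall or the aldehyde may degrade under the excess hydroxide. The fallback sets out from 1 and comes back at 4. Decarboxylative trichloromethylation of 1 (CCl3CO2Na, CCl3CO2H, DMF, rt) gives 3-bromo-2-methoxy-5-(2,2,2-trichloro-1-hydroxyethyl)phenol F3. Reductive Jocic homologation (NaBH4, NaOH, t-BuOH, 55 °C; gem-dichloroepoxide opened by hydride at the benzylic carbon) gives 2-(3-bromo-5-hydroxy-4-methoxyphenyl)acetic acid F4. Fischer esterification (MeOH, cat. H2SO4, reflux) gives 4.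

Step 4 is the third risk. The second bromine may partly enter between OMe and CH3, or a third bromine may be introduced, and the isomers would be hard to separate. This fallback does not set out from a numbered compound of the route: purchased vanillin F5 takes the place of 7, and the route is rejoined at 8. Bromination of vanillin F5 (Br2, 2.2 equiv, iron powder, AcOH) gives 2,3-dibromo-4-hydroxy-5-methoxybenzaldehyde F6, in which the formyl group secures the 2,3-dibromo pattern. Ionic hydrogenation of the formyl group to methyl (Et3SiH, TFA, 50 °C) gives 8.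

**Further compounds**

F1 | step 7 | 2,3-dibromo-4,5-bis(tert-butyldimethylsilyloxy)benzyl bromide | BrCc1cc(O[Si](C)(C)C(C)(C)C)c(O[Si](C)(C)C(C)(C)C)c(Br)c1Br
F2 | step 7 | methyl (E)-2-[3-bromo-5-(tert-butyldimethylsilyloxy)-4-methoxyphenyl]-3-[2,3-dibromo-4,5-bis(tert-butyldimethylsilyloxy)phenyl]prop-2-enoate | COC(=O)/C(c1cc(O[Si](C)(C)C(C)(C)C)c(OC)c(Br)c1)=C/c1cc(O[Si](C)(C)C(C)(C)C)c(O[Si](C)(C)C(C)(C)C)c(Br)c1Br
F3 | step 1 | 3-bromo-2-methoxy-5-(2,2,2-trichloro-1-hydroxyethyl)phenol (racemic) | COc1c(O)cc(C(O)C(Cl)(Cl)Cl)cc1Br
F4 | step 1 | 2-(3-bromo-5-hydroxy-4-methoxyphenyl)acetic acid | COc1c(O)cc(CC(=O)O)cc1Br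
F5 | step 4 | vanillin (4-hydroxy-3-methoxybenzaldehyde, purchased) | COc1cc(C=O)ccc1O
F6 | step 4 | 2,3-dibromo-4-hydroxy-5-methoxybenzaldehyde | COc1cc(C=O)c(Br)c(Br)c1O
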